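**Retrosynthetic overview**

1. Numbering: C1 = CH(aryl), C2 = CH(CO2R), C3(CO2R)=C4H, ring A = C4a–C8a with O7/O8, ring C = pendant catechol. The strategy rests on the vicinal C1–H/C2–H pair (C1 carries rings A and C; C2 carries CO2R and the C3 carboxymethyl arm), which is the syn-H2 adduct of a Z β,β-diaryl itaconate half-ester.
2. Target ⇒ BCl3 debenzylation of 24 ⇒ core diacid 19 + 2 × (S)-α-triflyloxy ester 23 (double carboxylate SN2, inversion to the two (R) side chains).
3. Ring B is the only ring made (A and C are bought arenes) and is closed last in the core: C3–C4 by intramolecular Stobbe condensation of aldehyde 17, whose CHO comes from the C4a bromide.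
4. C1 and C2 ⇒ Rh-catalysed asymmetric syn-hydrogenation of the Z tetrasubstituted olefin 14 (no ring formed).
5. 14 ⇒ ynoate 6 + the cuprate from ring-C aryl Grignard reagent 9 + tert-butyl bromoacetate (syn-carbocupration/alkylation); side chain ⇒ the same Grignard stock 9 + methyl (S)-glycidate.

Key step: step 9

Assumption: the sense of induction of the bisphosphine cannot be assigned with certainty in advance for this hindered substrate; the two enantiomers of Et-DuPhos are equally available, and the configuration of the product from one calibration run settles the choice.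

**Route**

Step 1
Reactants: 1 2,3-dihydroxybenzaldehyde
Product: 2 2,3-bis(benzyloxy)benzaldehyde
Conditions: BnBr, K2CO3, DMF, 60 °C
Reagents that add atoms: benzyl bromide, BrCc1ccccc1
Why: Williamson etherification of both phenols; the aldehyde is inert to carbonate.

Step 2
Reactants: 2 2,3-bis(benzyloxy)benzaldehyde
Product: 3 2,3-bis(benzyloxy)-6-bromobenzaldehyde
Conditions: NBS, DMF, rt, dark
Reagents that add atoms: N-bromosuccinimide, O=C1CCC(=O)N1Br
Why: Electrophilic aromatic bromination is expected para to the conjugated 3-benzyloxy group (C6), as known for 2,3-dimethoxybenzaldehyde, because the flanked 2-alkoxy group is twisted out of conjugation.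

Step 3
Reactants: 3 2,3-bis(benzyloxy)-6-bromobenzaldehyde
Product: 4 1,2-bis(benzyloxy)-4-bromo-3-ethynylbenzene
Conditions: dimethyl (1-diazo-2-oxopropyl)phosphonate, K2CO3, MeOH/THF, rt
Reagents that add atoms: dimethyl (1-diazo-2-oxopropyl)phosphonate, COP(=O)(OC)C(=[N+]=[N-])C(C)=O
Why: Seyferth–Gilbert homologation in its Ohira–Bestmann form turns the non-enolisable aryl aldehyde into the terminal alkyne under carbonate conditions that leave the aryl bromide and benzyl ethers untouched.

Step 4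
Reactants: 4 1,2-bis(benzyloxy)-4-bromo-3-ethynylbenzene
Product: 6 methyl 3-[2,3-bis(benzyloxy)-6-bromophenyl]prop-2-ynoate, via lithium [2,3-bis(benzyloxy)-6-bromophenyl]acetylide 5 (not isolated)
Conditions: LiHMDS, THF, −78 °C; ClCO2Me, −78 → 0 °C
Reagents that add atoms: methyl chloroformate, COC(=O)Cl
Why: An amide base deprotonates the alkyne without bromine–lithium exchange at the aryl bromide, and the acetylide is C-acylated by the chloroformate.

Step 5
Reactants: 7 4-bromocatechol
Product: 8 4-bromo-1,2-bis(benzyloxy)benzene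
Conditions: BnBr, K2CO3, DMF, 60 °C
Reagents that add atoms: benzyl bromide, BrCc1ccccc1
Why: Williamson etherification of both phenols.

Step 6
Reactants: 8 4-bromo-1,2-bis(benzyloxy)benzene
Product: 9 [3,4-bis(benzyloxy)phenyl]magnesium bromide
Conditions: Mg turnings (I2 cat.), THF, 40 °C; kept under argon as a titrated THF stock solution
Reagents that add atoms: magnesium, [Mg]
Why: Grignard formation by oxidative insertion of magnesium into the aryl C–Br bond; the aryl benzyl ethers are inert to the arylmagnesium species, and one titrated stock solution serves both step 7 and step 13.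

Step 7
Reactants: 9 [3,4-bis(benzyloxy)phenyl]magnesium bromide (2.4 equiv); 6 methyl 3-[2,3-bis(benzyloxy)-6-bromophenyl]prop-2-ynoate; 10 tert-butyl bromoacetate
Product: 13 4-tert-butyl 1-methyl (2Z)-2-{[2,3-bis(benzyloxy)-6-bromophenyl][3,4-bis(benzyloxy)phenyl]methylidene}butanedioate, via bromomagnesium bis[3,4-bis(benzyloxy)phenyl]cuprate(I) 11 (not isolated), via bromomagnesium [3,4-bis(benzyloxy)phenyl]{(E)-2-[2,3-bis(benzyloxy)-6-bromophenyl]-2-[3,4-bis(benzyloxy)phenyl]-1-(methoxycarbonyl)ethenyl}cuprate(I) 12 (not isolated)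
Conditions: CuBr·SMe2 (0.5 equiv per ArMgBr), THF, −40 °C; 6, −78 °C; HMPA, 10, −78 → −40 °C; aq NH4Cl
Reagents that add atoms: none
Why: Syn-carbocupration of the alkynoate by the Gilman-type diarylcuprate places the new aryl group and copper cis, and the α-cuprio enoate is alkylated with retention by the reactive α-bromo ester in HMPA at low temperature before it can equilibrate through the allenolate (conjugate addition–alkylation of ynoates), so the pendant aryl ends cis to the CH2CO2tBu arm (Z olefin).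

Step 8
Reactants: 13 4-tert-butyl 1-methyl (2Z)-2-{[2,3-bis(benzyloxy)-6-bromophenyl][3,4-bis(benzyloxy)phenyl]methylidene}butanedioate
Product: 14 (3Z)-4-[2,3-bis(benzyloxy)-6-bromophenyl]-4-[3,4-bis(benzyloxy)phenyl]-3-(methoxycarbonyl)but-3-enoic acid
Conditions: TFA/CH2Cl2 (1:4), 0 °C, short reaction time
Reagents that add atoms: none
Why: Acidolysis of the tert-butyl ester (loss of isobutylene) frees the arm carboxylic acid; the methyl ester, aryl benzyl ethers, aryl bromide and the ester-deactivated olefin should tolerate brief exposure at 0 °C.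

Step 9
Reactants: 14 (3Z)-4-[2,3-bis(benzyloxy)-6-bromophenyl]-4-[3,4-bis(benzyloxy)phenyl]-3-(methoxycarbonyl)but-3-enoic acid
Product: 15 (3R,4R)-4-[2,3-bis(benzyloxy)-6-bromophenyl]-4-[3,4-bis(benzyloxy)phenyl]-3-(methoxycarbonyl)butanoic acid
Conditions: [Rh(cod)(Et-DuPhos)]BF4 (5 mol %; catalyst enantiomer chosen for (3R,4R)-15), NaOMe (0.5 equiv), H2 (30 bar), MeOH/THF, 40 °C
Reagents that add atoms: none
Why: The arm carboxylate and the C1=C2 olefin of 14 chelate the cationic Rh(I)–bisphosphine centre, and oxidative addition of H2, migratory insertion and reductive elimination deliver both hydrogens to one face, as in the Rh–bisphospholane hydrogenation of Stobbe-derived β,β-disubstituted itaconate half-esters and of stereodefined tetrasubstituted β,β-diaryl olefins, the closest known reaction type. No ring is closed in this step. C1 and C2 are created together: their relative configuration follows from syn addition to the Z olefin (ring A cis to CO2Me, pendant aryl cis to CH2CO2H), which gives the pair that becomes trans in ring B, and their absolute configuration is set by the C2-symmetric ligand, which must deliver hydrogen to the olefin face that leads to (3R,4R)-15. The step needs a single olefin geometry, secured by the syn-carbocupration of step 7, and a single face, secured by two-point binding of the substrate through carboxylate and olefin. The di-ortho-substituted ring A makes 14 more hindered than reported substrates, hence the electron-rich phospholane ligand and elevated pressure; the aryl bromide, methyl ester and benzyl ethers are inert to cationic Rh/H2.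

Step 10
Reactants: 15 (3R,4R)-4-[2,3-bis(benzyloxy)-6-bromophenyl]-4-[3,4-bis(benzyloxy)phenyl]-3-(methoxycarbonyl)butanoic acid
Product: 16 dimethyl (2R)-2-{(R)-[2,3-bis(benzyloxy)-6-bromophenyl][3,4-bis(benzyloxy)phenyl]methyl}butanedioate
Conditions: MeI, KHCO3, DMF, rt
Reagents that add atoms: iodomethane, CI
Why: SN2 O-methylation of the carboxylate under bicarbonate, a base too weak to enolise C2.

Step 11
Reactants: 16 dimethyl (2R)-2-{(R)-[2,3-bis(benzyloxy)-6-bromophenyl][3,4-bis(benzyloxy)phenyl]methyl}butanedioate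
Product: 17 dimethyl (2R)-2-{(R)-[2,3-bis(benzyloxy)-6-formylphenyl][3,4-bis(benzyloxy)phenyl]methyl}butanedioate
Conditions: Pd(OAc)2 (3 mol %), BuPAd2 (9 mol %), TMEDA (1 equiv), CO/H2 (1:1, 5 bar), toluene, 100 °C
Reagents that add atoms: carbon monoxide, [C-]#[O+]
Why: Pd-catalysed reductive carbonylation of the aryl bromide (oxidative addition, CO insertion, hydrogenolysis of the acyl–Pd bond) installs C4 as CHO; esters and benzyl ethers are inert to the homogeneous catalyst and the amine base does not enolise the diester.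

Step 12
Reactants: 17 dimethyl (2R)-2-{(R)-[2,3-bis(benzyloxy)-6-formylphenyl][3,4-bis(benzyloxy)phenyl]methyl}butanedioate
Product: 19 (1R,2S)-7,8-bis(benzyloxy)-1-[3,4-bis(benzyloxy)phenyl]-1,2-dihydronaphthalene-2,3-dicarboxylic acid, via (1R,2S)-7,8-bis(benzyloxy)-1-[3,4-bis(benzyloxy)phenyl]-3-(methoxycarbonyl)-1,2-dihydronaphthalene-2-carboxylic acid 18 (not isolated)
Conditions: KOtBu, THF/t-BuOH (10:1), −20 → 0 °C; then LiOH, H2O/MeOH, 40 °C, degassed; 1 M HCl
Reagents that add atoms: lithium hydroxide, [Li+].[OH-]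
Why: Intramolecular Stobbe condensation: the less hindered arm enolate (C3) adds to the aldehyde to close ring B, the alkoxide lactonises onto the C2 ester and E1cB opening gives C3=C4 and a C2 carboxylate that is no longer enolisable, so the C1/C2 relationship is kept; LiOH then hydrolyses the remaining conjugated methyl ester, and any diester formed by direct dehydration of the aldol converges on the same diacid.

Step 13
Reactants: 9 [3,4-bis(benzyloxy)phenyl]magnesium bromide; 20 methyl (2S)-oxirane-2-carboxylate (methyl (S)-glycidate)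
Product: 21 methyl (2S)-3-[3,4-bis(benzyloxy)phenyl]-2-hydroxypropanoate
Conditions: CuBr·SMe2 (10 mol %), THF, −40 → −20 °C; aq NH4Cl
Reagents that add atoms: none
Why: Copper-catalysed SN2 opening of the glycidate at its unsubstituted C3 by the aryl Grignard reagent; no bond to C2 is touched, so the (S) configuration of 20 is carried into 21.

Step 14
Reactants: 21 methyl (2S)-3-[3,4-bis(benzyloxy)phenyl]-2-hydroxypropanoate
Product: 22 benzyl (2S)-3-[3,4-bis(benzyloxy)phenyl]-2-hydroxypropanoate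
Conditions: BnOH (5 equiv), Ti(OiPr)4 (10 mol %), toluene, 90 °C, MeOH distilled off
Reagents that add atoms: benzyl alcohol, OCc1ccccc1
Why: Titanate-catalysed transesterification, helped by chelation of the α-hydroxy ester, exchanges OMe for OBn without touching the stereocentre, so that the side-chain carboxyl is released later together with the benzyl ethers.

Step 15
Reactants: 22 benzyl (2S)-3-[3,4-bis(benzyloxy)phenyl]-2-hydroxypropanoate
Product: 23 benzyl (2S)-3-[3,4-bis(benzyloxy)phenyl]-2-{[(trifluoromethyl)sulfonyl]oxy}propanoate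
Conditions: Tf2O, 2,6-lutidine, CH2Cl2, −78 → −40 °C; used at once
Reagents that add atoms: trifluoromethanesulfonic anhydride, O=S(=O)(OS(=O)(=O)C(F)(F)F)C(F)(F)F
Why: O-sulfonylation of the secondary alcohol; no bond to the stereocentre is broken, so (S) is retained, and the adjacent ester disfavours ionisation of the triflate.

Step 16
Reactants: 19 (1R,2S)-7,8-bis(benzyloxy)-1-[3,4-bis(benzyloxy)phenyl]-1,2-dihydronaphthalene-2,3-dicarboxylic acid; 23 benzyl (2S)-3-[3,4-bis(benzyloxy)phenyl]-2-{[(trifluoromethyl)sulfonyl]oxy}propanoate (2.3 equiv)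
Product: 24 bis{(2R)-1-(benzyloxy)-3-[3,4-bis(benzyloxy)phenyl]-1-oxopropan-2-yl} (1R,2S)-7,8-bis(benzyloxy)-1-[3,4-bis(benzyloxy)phenyl]-1,2-dihydronaphthalene-2,3-dicarboxylate
Conditions: Cs2CO3 (1.0 equiv), MeCN, rt; then 23, MeCN/CH2Cl2, −20 → 0 °C
Reagents that add atoms: none
Why: Double SN2 O-alkylation of the dicaesium carboxylate by the α-triflyloxy ester, with inversion at each side-chain carbon ((S) → (R)); the acids are never activated, so neither a cyclic anhydride nor a retentive acyl-transfer pathway is open, and C1/C2 are untouched.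

Step 17
Reactants: 24 bis{(2R)-1-(benzyloxy)-3-[3,4-bis(benzyloxy)phenyl]-1-oxopropan-2-yl} (1R,2S)-7,8-bis(benzyloxy)-1-[3,4-bis(benzyloxy)phenyl]-1,2-dihydronaphthalene-2,3-dicarboxylate
Product: 25 CNP0244800.2, bis[(1R)-1-carboxy-2-(3,4-dihydroxyphenyl)ethyl] (1R,2S)-1-(3,4-dihydroxyphenyl)-7,8-dihydroxy-1,2-dihydronaphthalene-2,3-dicarboxylate
Conditions: BCl3 (excess), pentamethylbenzene, CH2Cl2, −78 → 0 °C; then H2O; reversed-phase purification under argon
Reagents that add atoms: none
Why: Lewis acid-assisted C–O heterolysis by BCl3, with pentamethylbenzene as benzyl-cation scavenger, should cleave the eight aryl benzyl ethers and both benzyl esters without reducing C3=C4 (as hydrogenolysis might) and without cleaving the secondary alkyl esters, whose α-carboxyl carbon cannot ionise.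

**Compound list**

1 | 2,3-dihydroxybenzaldehyde | O=Cc1cccc(O)c1O | starting material
2 | 2,3-bis(benzyloxy)benzaldehyde | O=Cc1cccc(OCc2ccccc2)c1OCc1ccccc1 | intermediate
3 | 2,3-bis(benzyloxy)-6-bromobenzaldehyde | O=Cc1c(Br)ccc(OCc2ccccc2)c1OCc1ccccc1 | intermediate
4 | 1,2-bis(benzyloxy)-4-bromo-3-ethynylbenzene | C#Cc1c(Br)ccc(OCc2ccccc2)c1OCc1ccccc1 | intermediate
5 | lithium [2,3-bis(benzyloxy)-6-bromophenyl]acetylide | [Li]C#Cc1c(Br)ccc(OCc2ccccc2)c1OCc1ccccc1 | intermediate
6 | methyl 3-[2,3-bis(benzyloxy)-6-bromophenyl]prop-2-ynoate | COC(=O)C#Cc1c(Br)ccc(OCc2ccccc2)c1OCc1ccccc1 | intermediate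
7 | 4-bromocatechol | Oc1ccc(Br)cc1O | starting material
8 | 4-bromo-1,2-bis(benzyloxy)benzene | Brc1ccc(OCc2ccccc2)c(OCc2ccccc2)c1 | intermediate
9 | [3,4-bis(benzyloxy)phenyl]magnesium bromide | Br[Mg]c1ccc(OCc2ccccc2)c(OCc2ccccc2)c1 | intermediate
10 | tert-butyl bromoacetate | CC(C)(C)OC(=O)CBr | starting material
11 | bromomagnesium bis[3,4-bis(benzyloxy)phenyl]cuprate(I) | Br[Mg+].[Cu-](c1ccc(OCc2ccccc2)c(OCc2ccccc2)c1)c1ccc(OCc2ccccc2)c(OCc2ccccc2)c1 | intermediate
12 | bromomagnesium [3,4-bis(benzyloxy)phenyl]{(E)-2-[2,3-bis(benzyloxy)-6-bromophenyl]-2-[3,4-bis(benzyloxy)phenyl]-1-(methoxycarbonyl)ethenyl}cuprate(I), copper cis to the newly added aryl group | Br[Mg+].COC(=O)/C([Cu-]c1ccc(OCc2ccccc2)c(OCc2ccccc2)c1)=C(/c1ccc(OCc2ccccc2)c(OCc2ccccc2)c1)c1c(Br)ccc(OCc2ccccc2)c1OCc1ccccc1 | intermediate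
13 | 4-tert-butyl 1-methyl (2Z)-2-{[2,3-bis(benzyloxy)-6-bromophenyl][3,4-bis(benzyloxy)phenyl]methylidene}butanedioate | CC(C)(C)OC(=O)C/C(C(=O)OC)=C(/c1c(Br)ccc(OCc2ccccc2)c1OCc1ccccc1)c1ccc(OCc2ccccc2)c(OCc2ccccc2)c1 | intermediate
14 | (3Z)-4-[2,3-bis(benzyloxy)-6-bromophenyl]-4-[3,4-bis(benzyloxy)phenyl]-3-(methoxycarbonyl)but-3-enoic acid | OC(=O)C/C(C(=O)OC)=C(/c1c(Br)ccc(OCc2ccccc2)c1OCc1ccccc1)c1ccc(OCc2ccccc2)c(OCc2ccccc2)c1 | intermediate
15 | (3R,4R)-4-[2,3-bis(benzyloxy)-6-bromophenyl]-4-[3,4-bis(benzyloxy)phenyl]-3-(methoxycarbonyl)butanoic acid | Brc1ccc(OCc2ccccc2)c(OCc2ccccc2)c1[C@@H](c1ccc(OCc2ccccc2)c(OCc2ccccc2)c1)[C@@H](CC(=O)O)C(=O)OC | intermediate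
16 | dimethyl (2R)-2-{(R)-[2,3-bis(benzyloxy)-6-bromophenyl][3,4-bis(benzyloxy)phenyl]methyl}butanedioate | Brc1ccc(OCc2ccccc2)c(OCc2ccccc2)c1[C@@H](c1ccc(OCc2ccccc2)c(OCc2ccccc2)c1)[C@@H](CC(=O)OC)C(=O)OC | intermediate
17 | dimethyl (2R)-2-{(R)-[2,3-bis(benzyloxy)-6-formylphenyl][3,4-bis(benzyloxy)phenyl]methyl}butanedioate | O=Cc1ccc(OCc2ccccc2)c(OCc2ccccc2)c1[C@@H](c1ccc(OCc2ccccc2)c(OCc2ccccc2)c1)[C@@H](CC(=O)OC)C(=O)OC | intermediate
18 | (1R,2S)-7,8-bis(benzyloxy)-1-[3,4-bis(benzyloxy)phenyl]-3-(methoxycarbonyl)-1,2-dihydronaphthalene-2-carboxylic acid | COC(=O)C1=Cc2ccc(OCc3ccccc3)c(OCc3ccccc3)c2[C@@H](c2ccc(OCc3ccccc3)c(OCc3ccccc3)c2)[C@@H]1C(=O)O | intermediate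
19 | (1R,2S)-7,8-bis(benzyloxy)-1-[3,4-bis(benzyloxy)phenyl]-1,2-dihydronaphthalene-2,3-dicarboxylic acid | OC(=O)C1=Cc2ccc(OCc3ccccc3)c(OCc3ccccc3)c2[C@@H](c2ccc(OCc3ccccc3)c(OCc3ccccc3)c2)[C@@H]1C(=O)O | intermediate
20 | methyl (2S)-oxirane-2-carboxylate | COC(=O)[C@@H]1CO1 | starting material
21 | methyl (2S)-3-[3,4-bis(benzyloxy)phenyl]-2-hydroxypropanoate | COC(=O)[C@@H](O)Cc1ccc(OCc2ccccc2)c(OCc2ccccc2)c1 | intermediate
22 | benzyl (2S)-3-[3,4-bis(benzyloxy)phenyl]-2-hydroxypropanoate | O=C(OCc1ccccc1)[C@@H](O)Cc1ccc(OCc2ccccc2)c(OCc2ccccc2)c1 | intermediate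
23 | benzyl (2S)-3-[3,4-bis(benzyloxy)phenyl]-2-{[(trifluoromethyl)sulfonyl]oxy}propanoate | O=C(OCc1ccccc1)[C@@H](OS(=O)(=O)C(F)(F)F)Cc1ccc(OCc2ccccc2)c(OCc2ccccc2)c1 | intermediate
24 | bis{(2R)-1-(benzyloxy)-3-[3,4-bis(benzyloxy)phenyl]-1-oxopropan-2-yl} (1R,2S)-7,8-bis(benzyloxy)-1-[3,4-bis(benzyloxy)phenyl]-1,2-dihydronaphthalene-2,3-dicarboxylate | O=C(O[C@H](Cc1ccc(OCc2ccccc2)c(OCc2ccccc2)c1)C(=O)OCc1ccccc1)C1=Cc2ccc(OCc3ccccc3)c(OCc3ccccc3)c2[C@@H](c2ccc(OCc3ccccc3)c(OCc3ccccc3)c2)[C@@H]1C(=O)O[C@H](Cc1ccc(OCc2ccccc2)c(OCc2ccccc2)c1)C(=O)OCc1ccccc1 | intermediate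
25 | CNP0244800.2, bis[(1R)-1-carboxy-2-(3,4-dihydroxyphenyl)ethyl] (1R,2S)-1-(3,4-dihydroxyphenyl)-7,8-dihydroxy-1,2-dihydronaphthalene-2,3-dicarboxylate | O=C(O[C@H](Cc1ccc(O)c(O)c1)C(=O)O)C1=Cc2ccc(O)c(O)c2[C@@H](c2ccc(O)c(O)c2)[C@@H]1C(=O)O[C@H](Cc1ccc(O)c(O)c1)C(=O)O | target

**Step count and risks**

Total steps: 17. Longest linear sequence: 12 steps (steps 1–4, 7–12, 16, 17, from 2,3-dihydroxybenzaldehyde).

Steps most likely to fail:

1. Step 9 (key hydrogenation). The crowded tetrasubstituted olefin, flanked by a di-ortho-substituted aryl group, may fail to coordinate and insert, or hydrogen may be delivered with poor facial discrimination. The fallback builds C1 by conjugate addition and lets C2 settle thermodynamically in ring B; it sets out from 3 and comes back at 18. Horner–Wadsworth–Emmons olefination of 3 with tert-butyl diethylphosphonoacetate (NaH, THF) should give tert-butyl (2E)-3-[2,3-bis(benzyloxy)-6-bromophenyl]prop-2-enoate F1. Rh(I)/chiral diene-catalysed asymmetric 1,4-addition of 3,4-bis(benzyloxy)phenylboronic acid (KOH, dioxane/H2O; ligand hand chosen for R) should set C1 in tert-butyl (3R)-3-[2,3-bis(benzyloxy)-6-bromophenyl]-3-[3,4-bis(benzyloxy)phenyl]propanoate F2. Enolate alkylation (LDA, THF, −78 °C; methyl bromoacetate) should give 1-tert-butyl 4-methyl 2-{(R)-[2,3-bis(benzyloxy)-6-bromophenyl][3,4-bis(benzyloxy)phenyl]methyl}butanedioate F3 as a mixture of C2 epimers. Reductive carbonylation as in step 11 should give the corresponding aldehyde, 1-tert-butyl 4-methyl 2-{(R)-[2,3-bis(benzyloxy)-6-formylphenyl][3,4-bis(benzyloxy)phenyl]methyl}butanedioate F4. NaOMe in MeOH/THF should effect aldol condensation through the arm enolate; lactonisation onto the tert-butyl ester is disfavoured, so the diester is expected, and the same conditions should equilibrate the now acidic C2–H to the thermodynamically preferred trans isomer, 2-tert-butyl 3-methyl (1R,2S)-7,8-bis(benzyloxy)-1-[3,4-bis(benzyloxy)phenyl]-1,2-dihydronaphthalene-2,3-dicarboxylate F5. TFA/CH2Cl2 then frees the C2 acid to give 18, which is saponified as in the second stage of step 12.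

2. Step 7 (carbocupration/alkylation). The α-cuprio enoate may equilibrate through the allenolate before it is alkylated (loss of olefin geometry), or the bromoacetate may undergo halogen–copper exchange instead of alkylating. The fallback separates the two events; it sets out from 6 and comes back at 13. The same cuprate addition to 6 is quenched at −78 °C with iodine, a fast and stereoretentive trap, to give methyl (2E)-3-[2,3-bis(benzyloxy)-6-bromophenyl]-3-[3,4-bis(benzyloxy)phenyl]-2-iodoprop-2-enoate F6. The arm is then attached by Pd-catalysed Negishi coupling of F6 with the Reformatsky reagent made from 10 and zinc (Pd2(dba)3/XPhos, THF, rt); this coupling is stereoretentive and should favour the activated vinyl iodide over the hindered aryl bromide, giving 13.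

3. Step 11 (formylation). Oxidative addition next to the bulky ortho substituent may be slow, so that hydrodebromination outruns CO insertion. The fallback sets out from 16 and comes back at 17. Stille coupling of 16 with tributyl(vinyl)stannane (Pd(PPh3)4, toluene, 100 °C; base-free, so C2 is safe) should give dimethyl (2R)-2-{(R)-[2,3-bis(benzyloxy)-6-ethenylphenyl][3,4-bis(benzyloxy)phenyl]methyl}butanedioate F7. Lemieux–Johnson cleavage of the vinyl group (OsO4 cat., NaIO4, 2,6-lutidine, dioxane/H2O) then gives 17.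

**Further compounds**

F1 | step 9 | tert-butyl (2E)-3-[2,3-bis(benzyloxy)-6-bromophenyl]prop-2-enoate | CC(C)(C)OC(=O)/C=C/c1c(Br)ccc(OCc2ccccc2)c1OCc1ccccc1
F2 | step 9 | tert-butyl (3R)-3-[2,3-bis(benzyloxy)-6-bromophenyl]-3-[3,4-bis(benzyloxy)phenyl]propanoate | Brc1ccc(OCc2ccccc2)c(OCc2ccccc2)c1[C@@H](c1ccc(OCc2ccccc2)c(OCc2ccccc2)c1)CC(=O)OC(C)(C)C
F3 | step 9 | 1-tert-butyl 4-methyl 2-{(R)-[2,3-bis(benzyloxy)-6-bromophenyl][3,4-bis(benzyloxy)phenyl]methyl}butanedioate (mixture of C2 epimers) | Brc1ccc(OCc2ccccc2)c(OCc2ccccc2)c1[C@@H](c1ccc(OCc2ccccc2)c(OCc2ccccc2)c1)C(CC(=O)OC)C(=O)OC(C)(C)C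
F4 | step 9 | 1-tert-butyl 4-methyl 2-{(R)-[2,3-bis(benzyloxy)-6-formylphenyl][3,4-bis(benzyloxy)phenyl]methyl}butanedioate (mixture of C2 epimers) | O=Cc1ccc(OCc2ccccc2)c(OCc2ccccc2)c1[C@@H](c1ccc(OCc2ccccc2)c(OCc2ccccc2)c1)C(CC(=O)OC)C(=O)OC(C)(C)C
F5 | step 9 | 2-tert-butyl 3-methyl (1R,2S)-7,8-bis(benzyloxy)-1-[3,4-bis(benzyloxy)phenyl]-1,2-dihydronaphthalene-2,3-dicarboxylate | COC(=O)C1=Cc2ccc(OCc3ccccc3)c(OCc3ccccc3)c2[C@@H](c2ccc(OCc3ccccc3)c(OCc3ccccc3)c2)[C@@H]1C(=O)OC(C)(C)C
F6 | step 7 | methyl (2E)-3-[2,3-bis(benzyloxy)-6-bromophenyl]-3-[3,4-bis(benzyloxy)phenyl]-2-iodoprop-2-enoate | COC(=O)/C(I)=C(/c1ccc(OCc2ccccc2)c(OCc2ccccc2)c1)c1c(Br)ccc(OCc2ccccc2)c1OCc1ccccc1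
F7 | step 11 | dimethyl (2R)-2-{(R)-[2,3-bis(benzyloxy)-6-ethenylphenyl][3,4-bis(benzyloxy)phenyl]methyl}butanedioate | C=Cc1ccc(OCc2ccccc2)c(OCc2ccccc2)c1[C@@H](c1ccc(OCc2ccccc2)c(OCc2ccccc2)c1)[C@@H](CC(=O)OC)C(=O)OC
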